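The ten-membered ring is derived from a thirteen-membered cyclic ether in which oxygen bridges C6 and C13. The feature exploited is the homoallylic alcohol pattern C6(O)–C7–C11(=C13) where the γ-lactone meets the ten-membered ring: a [2,3]-Wittig shift of the boron enolate of α-allyloxy enone 25 forms C6–C7, breaks O–C13, contracts the ring to the C1–C10 carbocycle, moves the alkene to C11=C13 and sets C6 and C7 in one operation. Enone 25 already holds the E C1=C2 alkene, the C4 methylene, C12 as a protected alcohol and an 8S silyl ether, chosen so that attack anti to its C–O bond selects the required C7 face; C8 is inverted when the tiglate is installed.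

Key step: step 15

Numbering used throughout: ring C1=C2, C3, C4(=C15), C5, C6, C7, C8, C9, C10 (methyl C14); lactone carbons C11(=C13) and C12. In the target H6, the C5 acetate, the C8 ester and the C10 methyl are β; H7 and the C10 hydroxyl are α.
Remark: commercial (R)-(−)-linalool is taken as enantiomerically enriched; its carbinol carbon becomes C10, and material from the minor enantiomer is removed as a diastereomer after step 7.

Step 1
Reactants: 1 2,3-dibromopropene; 2 vinylmagnesium bromide
Product: 3 2-bromopenta-1,4-diene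
Conditions: CuI (5 mol%), THF, 0 to 20 °C
Reagents that add atoms: none
Why: Copper-catalysed coupling of a vinyl Grignard reagent at the allylic bromide (allylic substitution, in which direct and transposed attack give the same product) should leave the vinylic C–Br bond untouched.

Step 2
Reactants: 4 triethyl phosphonoacetate; 5 paraformaldehyde
Product: 7 ethyl 2-(diethoxyphosphoryl)acrylate, via methanol adduct 6 (not isolated)
Conditions: piperidine (cat.), MeOH, reflux; then TsOH·H2O (cat.), toluene, reflux with distillation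
Reagents that add atoms: none
Why: Knoevenagel condensation of the active methylene compound with formaldehyde gives the acrylate, which is held as its methanol adduct and released by acid-catalysed loss of methanol.

Step 3
Reactants: 7 ethyl 2-(diethoxyphosphoryl)acrylate; 8 4-methoxybenzyl alcohol
Product: 9 ethyl 2-(diethoxyphosphoryl)-3-[(4-methoxybenzyl)oxy]propanoate (racemic)
Conditions: KOt-Bu (10 mol%), THF, 0 to 20 °C; AcOH quench
Reagents that add atoms: none
Why: Base-catalysed oxa-Michael addition to the doubly activated alkene should be clean; the new stereocentre is racemic and disappears in step 7.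

Step 4
Reactants: 10 (R)-linalool
Product: 11 (R)-3,7-dimethyl-3-(triethylsilyloxy)octa-1,6-diene
Conditions: TESOTf, 2,6-lutidine, CH2Cl2, −78 to 0 °C
Reagents that add atoms: triethylsilyl trifluoromethanesulfonate, CC[Si](CC)(CC)OS(=O)(=O)C(F)(F)F
Why: Silylation of a tertiary alcohol with a silyl triflate and a hindered pyridine base leaves the stereocentre untouched.

Step 5
Reactants: 11 (R)-3,7-dimethyl-3-(triethylsilyloxy)octa-1,6-diene
Product: 13 (R)-4-methyl-4-(triethylsilyloxy)hex-5-enal, via ozonide 12 (not isolated)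
Conditions: O3, CH2Cl2, −78 °C, Sudan Red 7B as end-point indicator; then PPh3, −78 to 20 °C
Reagents that add atoms: ozone, [O-][O+]=O
Why: In this ozonolysis with reductive work-up the electron-rich trisubstituted alkene should react far faster than the vinyl group, and the dye marks the end point.

Step 6
Reactants: 13 (R)-4-methyl-4-(triethylsilyloxy)hex-5-enal; 3 2-bromopenta-1,4-diene (4 equiv)
Product: 14 (4R,5E)-8-bromo-4-methyl-4-(triethylsilyloxy)nona-5,8-dienal
Conditions: second-generation Hoveyda–Grubbs catalyst (5 mol%), CH2Cl2, 40 °C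
Reagents that add atoms: none
Why: In this olefin cross-metathesis the vinyl group on the fully substituted C10 cannot homodimerise and should couple with the unhindered terminal alkene of 3, whose 2-bromoalkene end is inert; the bulk at C10 enforces the E C1=C2 geometry.

Step 7
Reactants: 14 (4R,5E)-8-bromo-4-methyl-4-(triethylsilyloxy)nona-5,8-dienal; 9 ethyl 2-(diethoxyphosphoryl)-3-[(4-methoxybenzyl)oxy]propanoate
Product: 16 ethyl (2E,4S,6R,7E)-10-bromo-2-{[(4-methoxybenzyl)oxy]methyl}-6-methyl-4-(phenylaminooxy)-6-(triethylsilyloxy)undeca-2,7,10-trienoate, via aminoxy aldehyde 15 (not isolated)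
Conditions: D-proline (20 mol%), PhNO, DMSO, 20 °C; then 9, LiCl, DBU, MeCN, 0 °C
Reagents that add atoms: nitrosobenzene, O=Nc1ccccc1
Why: Enamine-catalysed α-aminoxylation, in which the D-proline carboxylic acid directs the nitroso oxygen to one enamine face to set C8 as S, is followed by Horner–Wadsworth–Emmons olefination under Masamune–Roush conditions, which places the ester carbon (C13) trans to C8.

Step 8
Reactants: 16 the aminoxy enoate of step 7
Product: 17 ethyl (2E,4S,6R,7E)-10-bromo-4-hydroxy-2-{[(4-methoxybenzyl)oxy]methyl}-6-methyl-6-(triethylsilyloxy)undeca-2,7,10-trienoate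
Conditions: Cu(OAc)2·H2O (30 mol%), EtOH, 20 °C
Reagents that add atoms: none
Why: Copper-mediated cleavage of the weak N–O bond frees the C8 hydroxyl, which cannot lactonise because the ester is trans to it.

Step 9
Reactants: 17 the γ-hydroxy enoate of step 8
Product: 18 ethyl (2E,4S,6R,7E)-10-bromo-4-(tert-butyldimethylsilyloxy)-2-{[(4-methoxybenzyl)oxy]methyl}-6-methyl-6-(triethylsilyloxy)undeca-2,7,10-trienoate
Conditions: TBSCl, imidazole, DMF, 20 °C
Reagents that add atoms: tert-butyldimethylsilyl chloride, CC(C)(C)[Si](C)(C)Cl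
Why: Imidazole-promoted silylation of a secondary alcohol is neutral enough for the enoate and the tertiary silyl ether.

Step 10
Reactants: 18 the silyl-protected enoate of step 9
Product: 19 (2Z,4S,6R,7E)-10-bromo-4-(tert-butyldimethylsilyloxy)-2-{[(4-methoxybenzyl)oxy]methyl}-6-methyl-6-(triethylsilyloxy)undeca-2,7,10-trien-1-ol (C13 carbinol trans to C8)
Conditions: i-Bu2AlH (2.5 equiv), CH2Cl2, −78 °C; aq. potassium sodium tartrate
Reagents that add atoms: none
Why: 1,2-Reduction of the unsaturated ester to the allylic alcohol leaves the alkenes, the vinyl bromide and the ethers untouched.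

Step 11
Reactants: 19 the C13 allylic alcohol; 20 2-bromo-N-methoxy-N-methylacetamide
Product: 21 N-methoxy-N-methyl-2-{[(2E,4S,6R,7E)-10-bromo-4-(tert-butyldimethylsilyloxy)-2-{[(4-methoxybenzyl)oxy]methyl}-6-methyl-6-(triethylsilyloxy)undeca-2,7,10-trien-1-yl]oxy}acetamide
Conditions: NaH, THF, 0 °C; then 20, Bu4NI (cat.), 0 to 20 °C
Reagents that add atoms: none
Why: In this Williamson ether synthesis the primary allylic alkoxide should displace the α-bromide faster than it attacks the amide carbonyl.

Step 12
Reactants: 21 the Weinreb amide of step 11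
Product: 22 2-{[(2E,4S,6R,7E)-10-bromo-4-(tert-butyldimethylsilyloxy)-2-{[(4-methoxybenzyl)oxy]methyl}-6-methyl-6-(triethylsilyloxy)undeca-2,7,10-trien-1-yl]oxy}acetaldehyde (C5 aldehyde)
Conditions: i-Bu2AlH (1.3 equiv), THF, −78 °C; aq. potassium sodium tartrate
Reagents that add atoms: none
Why: Reduction of a Weinreb amide stops at the aldehyde because the chelated tetrahedral aluminium adduct survives until work-up.

Step 13
Reactants: 22 the bromo aldehyde of step 12
Product: 24 thirteen-membered cyclic ether alcohol (ring C5(OH)–C6H2–O–C13H2–C11(C12H2OPMB)=C7H–C8H(OTBS)–C9H2–C10(CH3)(OTES)–C1H=C2H–C3H2–C4(=C15H2); 8S; 10R; C13 trans to C8; C1=C2 E; both C5 epimers), via alkenylchromium species 23 (not isolated)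
Conditions: CrCl2 (8 equiv), NiCl2 (10 mol%), DMSO, 20 °C, slow addition to a final 2 mM
Reagents that add atoms: none
Why: In the Nozaki–Hiyama–Kishi reaction the nickel-catalysed formation of an alkenylchromium species from the 2-bromoalkene and its chemoselective addition to the aldehyde should close the thirteen-membered ring at C4–C5 under high dilution; the C5 epimers converge in step 14.

Step 14
Reactants: 24 the macrocyclic allylic alcohol
Product: 25 thirteen-membered α-allyloxy enone (24 with C5 as ketone)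
Conditions: Dess–Martin periodinane, NaHCO3, CH2Cl2, 0 to 20 °C
Reagents that add atoms: none
Why: Buffered Dess–Martin oxidation of the allylic alcohol gives the enone without isomerising the skipped diene.

Step 15
Reactants: 25 the thirteen-membered α-allyloxy enone
Product: 28 ten-membered ketol (ring C1=C2 E; C3H2; C4(=C15H2); C5 ketone; C6H(OH) α-hydroxyl; C7H with H7α bearing C11(=C13H2)C12H2OPMB; C8H(OTBS) 8S; C9H2; C10(CH3)(OTES) 10R), via boron enolate 26 (not isolated), via boron alkoxide 27 (not isolated)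
Conditions: Bu2BOTf (1.5 equiv), iPr2NEt (2 equiv), degassed CH2Cl2, −78 to 0 °C; then MeOH, pH 7 buffer
Reagents that add atoms: none
Why: Proposed new method: Bu2BOTf and iPr2NEt enolise the ketone toward C6, the only site with α-hydrogens because C4 is the sp2 carbon of the enone, and boron enolate 26 then undergoes a concerted suprafacial [2,3]-shift through a five-centre envelope (C6, O, C13, C11, C7) in which C6–C7 forms as O–C13 breaks, leaving the C6 oxygen as boron alkoxide 27; the closest known reactions are the carbanion [2,3]-Wittig ring contraction of thirteen-membered allylic ethers to cyclodecenols and the boron-enolate [2,3]-Wittig rearrangement of acyclic α-allyloxy esters and ketones, whose combination on a macrocyclic enone is untested. The ten-membered carbocycle is closed transannularly as a ring contraction: the two carbons are already held five atoms apart by the ether bridge, so the closure runs through a five-membered cyclic transition state and is not an end-to-end macrocyclisation. The C6/C7 relationship (H6 anti to H7, as the trans-fused lactone requires) follows from the alkene geometry, C13 trans to C8, when C5 sits exo on the envelope, the course taken by the carbanion ring contractions. The absolute sense comes from C8: 1,3-allylic strain with C12 keeps H8 in the alkene plane and C6 should add to the C7 face anti to the bulky C8–OTBS bond (Felkin-type preference of a nucleophilic carbon), which for the 8S ether gives H7α and therefore H6β. The step also needs the [2,3] shift to win over the [1,2] shift and over the [3,3] (Claisen) shift of the same allyl enol ether; the allylic terminus, the covalent boron enolate (free potassium enolates are the ones known to prefer the [3,3] path) and the lower strain of a ten-membered than of a nine-membered product are relied on for this.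

Step 16
Reactants: 28 the ten-membered ketol
Product: 29 ketol diol (28 with C12 as free primary allylic alcohol)
Conditions: DDQ, CH2Cl2/pH 7 buffer (10:1), 0 °C
Reagents that add atoms: none
Why: Oxidative cleavage of the electron-rich benzyl ether through its oxocarbenium ion and hydrolysis should leave the silyl ethers and the ketol untouched.

Step 17
Reactants: 29 the ketol diol
Product: 32 5-oxo-6α,12-olide (trans-fused α-methylene-γ-butyrolactone; C8 OTBS; C10 OTES), via hydroxy enal 30 (not isolated), via lactol 31 (not isolated)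
Conditions: TEMPO (20 mol%), PhI(OAc)2 (2.5 equiv), CH2Cl2, 20 °C
Reagents that add atoms: none
Why: Nitroxyl-catalysed oxidation is selective for the primary allylic alcohol, the enal is trapped by the C6 hydroxyl as a five-membered lactol, and the lactol is oxidised on to the lactone (oxidative lactonisation of a 1,4-diol).

Step 18
Reactants: 32 the 5-oxo lactone
Product: 33 5β-hydroxy lactone (5S)
Conditions: NaBH4, CeCl3·7H2O, MeOH, −78 °C
Reagents that add atoms: none
Why: Luche reduction should give 1,2-reduction of the enone and spare the α-methylene lactone at low temperature, and hydride is expected to add anti to the C6–O bond (Felkin–Anh polar model) to give the 5β alcohol.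

Step 19
Reactants: 33 the 5β-hydroxy lactone
Product: 34 5β-acetoxy lactone (C8 OTBS; C10 OTES)
Conditions: Ac2O, pyridine, DMAP (cat.), CH2Cl2, 0 °C
Reagents that add atoms: acetic anhydride, CC(=O)OC(C)=O
Why: DMAP-catalysed acetylation of the only free hydroxyl group.

Step 20
Reactants: 34 the 5β-acetoxy lactone
Product: 35 5β-acetoxy-8α,10α-dihydroxy lactone (8S)
Conditions: HF·pyridine, pyridine, THF, 0 to 20 °C
Reagents that add atoms: none
Why: Buffered acidic fluoride should cleave both silyl ethers and leave the esters and the α-methylene lactone intact.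

Step 21
Reactants: 35 the 8α,10α-diol; 36 tiglic acid
Product: 38 target, 5β-acetoxy-10α-hydroxy-8β-[(E)-2-methylbut-2-enoyloxy]germacra-1(2)E,4(15),11(13)-trien-12,6α-olide (5S,6S,7R,8R,10R), via alkoxyphosphonium tiglate 37 (not isolated)
Conditions: PPh3, DIAD, toluene, 0 to 20 °C
Reagents that add atoms: none
Why: In this Mitsunobu esterification the secondary C8 hydroxyl is activated as its alkoxyphosphonium salt and displaced by tiglate with inversion (8S to 8R), while the tertiary C10 alcohol cannot be activated.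

Compound list
1 | 2,3-dibromopropene | C=C(Br)CBr | starting material
2 | vinylmagnesium bromide | C=C[Mg]Br | starting material
3 | 2-bromopenta-1,4-diene | C=CCC(Br)=C | intermediate
4 | triethyl phosphonoacetate | CCOC(=O)CP(=O)(OCC)OCC | starting material
5 | paraformaldehyde (formaldehyde source) | C=O | starting material
6 | ethyl 2-(diethoxyphosphoryl)-3-methoxypropanoate (racemic, not isolated) | CCOC(=O)C(COC)P(=O)(OCC)OCC | intermediate
7 | ethyl 2-(diethoxyphosphoryl)acrylate | CCOC(=O)C(=C)P(=O)(OCC)OCC | intermediate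
8 | 4-methoxybenzyl alcohol | COc1ccc(CO)cc1 | starting material
9 | ethyl 2-(diethoxyphosphoryl)-3-[(4-methoxybenzyl)oxy]propanoate (racemic) | CCOC(=O)C(COCc1ccc(OC)cc1)P(=O)(OCC)OCC | intermediate
10 | (R)-linalool | CC(C)=CCC[C@@](C)(O)C=C | starting material
11 | (R)-3,7-dimethyl-3-(triethylsilyloxy)octa-1,6-diene | CC(C)=CCC[C@@](C)(O[Si](CC)(CC)CC)C=C | intermediate
12 | ozonide of 11 at the trisubstituted alkene (1,2,4-trioxolane, not isolated) | CC1(C)OOC(CC[C@@](C)(O[Si](CC)(CC)CC)C=C)O1 | intermediate
13 | (R)-4-methyl-4-(triethylsilyloxy)hex-5-enal | O=CCC[C@@](C)(O[Si](CC)(CC)CC)C=C | intermediate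
14 | (4R,5E)-8-bromo-4-methyl-4-(triethylsilyloxy)nona-5,8-dienal | O=CCC[C@@](C)(O[Si](CC)(CC)CC)/C=C/CC(Br)=C | intermediate
15 | (2S,4R,5E)-8-bromo-4-methyl-2-(phenylaminooxy)-4-(triethylsilyloxy)nona-5,8-dienal (not isolated) | O=C[C@@H](ONc1ccccc1)C[C@@](C)(O[Si](CC)(CC)CC)/C=C/CC(Br)=C | intermediate
16 | ethyl (2E,4S,6R,7E)-10-bromo-2-{[(4-methoxybenzyl)oxy]methyl}-6-methyl-4-(phenylaminooxy)-6-(triethylsilyloxy)undeca-2,7,10-trienoate | CCOC(=O)/C(COCc1ccc(OC)cc1)=C/[C@@H](ONc1ccccc1)C[C@@](C)(O[Si](CC)(CC)CC)/C=C/CC(Br)=C | intermediate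
17 | ethyl (2E,4S,6R,7E)-10-bromo-4-hydroxy-2-{[(4-methoxybenzyl)oxy]methyl}-6-methyl-6-(triethylsilyloxy)undeca-2,7,10-trienoate | CCOC(=O)/C(COCc1ccc(OC)cc1)=C/[C@@H](O)C[C@@](C)(O[Si](CC)(CC)CC)/C=C/CC(Br)=C | intermediate
18 | ethyl (2E,4S,6R,7E)-10-bromo-4-(tert-butyldimethylsilyloxy)-2-{[(4-methoxybenzyl)oxy]methyl}-6-methyl-6-(triethylsilyloxy)undeca-2,7,10-trienoate | CCOC(=O)/C(COCc1ccc(OC)cc1)=C/[C@@H](O[Si](C)(C)C(C)(C)C)C[C@@](C)(O[Si](CC)(CC)CC)/C=C/CC(Br)=C | intermediate
19 | (2Z,4S,6R,7E)-10-bromo-4-(tert-butyldimethylsilyloxy)-2-{[(4-methoxybenzyl)oxy]methyl}-6-methyl-6-(triethylsilyloxy)undeca-2,7,10-trien-1-ol | OC/C(COCc1ccc(OC)cc1)=C/[C@@H](O[Si](C)(C)C(C)(C)C)C[C@@](C)(O[Si](CC)(CC)CC)/C=C/CC(Br)=C | intermediate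
20 | 2-bromo-N-methoxy-N-methylacetamide | CON(C)C(=O)CBr | starting material
21 | Weinreb amide, O-alkylated 19 (C13–O–C6H2–C5(=O)N(OMe)Me) | CON(C)C(=O)COC/C(COCc1ccc(OC)cc1)=C/[C@@H](O[Si](C)(C)C(C)(C)C)C[C@@](C)(O[Si](CC)(CC)CC)/C=C/CC(Br)=C | intermediate
22 | C5 aldehyde (C13–O–C6H2–C5HO) | O=CCOC/C(COCc1ccc(OC)cc1)=C/[C@@H](O[Si](C)(C)C(C)(C)C)C[C@@](C)(O[Si](CC)(CC)CC)/C=C/CC(Br)=C | intermediate
23 | C4 alkenylchromium dichloride of 22 (not isolated) | O=CCOC/C(COCc1ccc(OC)cc1)=C/[C@@H](O[Si](C)(C)C(C)(C)C)C[C@@](C)(O[Si](CC)(CC)CC)/C=C/CC(=C)[Cr](Cl)Cl | intermediate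
24 | thirteen-membered cyclic ether alcohol (8S,10R; C5 epimers) | OC1COC/C(COCc2ccc(OC)cc2)=C/[C@@H](O[Si](C)(C)C(C)(C)C)C[C@@](C)(O[Si](CC)(CC)CC)/C=C/CC1=C | intermediate
25 | thirteen-membered α-allyloxy enone (8S,10R), precursor of the key step | O=C1COC/C(COCc2ccc(OC)cc2)=C/[C@@H](O[Si](C)(C)C(C)(C)C)C[C@@](C)(O[Si](CC)(CC)CC)/C=C/CC1=C | intermediate
26 | dibutylboron enolate of 25 (C5(OBBu2)=C6, drawn Z; not isolated) | CCCCB(CCCC)O/C1=C\OC/C(COCc2ccc(OC)cc2)=C/[C@@H](O[Si](C)(C)C(C)(C)C)C[C@@](C)(O[Si](CC)(CC)CC)/C=C/CC1=C | intermediate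
27 | C6 O-dibutylboryl derivative of 28 (not isolated) | O=C1[C@@H](OB(CCCC)CCCC)[C@H](C(=C)COCc2ccc(OC)cc2)[C@@H](O[Si](C)(C)C(C)(C)C)C[C@@](C)(O[Si](CC)(CC)CC)/C=C/CC1=C | intermediate
28 | ten-membered ketol, product of the key step (C5 ketone, 6α-OH, H7α, 8S, 10R) | O=C1[C@@H](O)[C@H](C(=C)COCc2ccc(OC)cc2)[C@@H](O[Si](C)(C)C(C)(C)C)C[C@@](C)(O[Si](CC)(CC)CC)/C=C/CC1=C | intermediate
29 | ketol diol (C12 primary alcohol free) | O=C1[C@@H](O)[C@H](C(=C)CO)[C@@H](O[Si](C)(C)C(C)(C)C)C[C@@](C)(O[Si](CC)(CC)CC)/C=C/CC1=C | intermediate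
30 | hydroxy enal (C12 aldehyde, not isolated) | O=C1[C@@H](O)[C@H](C(=C)C=O)[C@@H](O[Si](C)(C)C(C)(C)C)C[C@@](C)(O[Si](CC)(CC)CC)/C=C/CC1=C | intermediate
31 | lactol (C12 epimers, not isolated) | C=C1C(O)O[C@H]2[C@H]1[C@@H](O[Si](C)(C)C(C)(C)C)C[C@@](C)(O[Si](CC)(CC)CC)/C=C/CC(=C)C2=O | intermediate
32 | 5-oxo-6α,12-olide | C=C1C(=O)O[C@H]2[C@H]1[C@@H](O[Si](C)(C)C(C)(C)C)C[C@@](C)(O[Si](CC)(CC)CC)/C=C/CC(=C)C2=O | intermediate
33 | 5β-hydroxy-6α,12-olide (5S) | C=C1C(=O)O[C@H]2[C@H]1[C@@H](O[Si](C)(C)C(C)(C)C)C[C@@](C)(O[Si](CC)(CC)CC)/C=C/CC(=C)[C@@H]2O | intermediate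
34 | 5β-acetoxy-6α,12-olide (C8 OTBS, C10 OTES) | C=C1C(=O)O[C@H]2[C@H]1[C@@H](O[Si](C)(C)C(C)(C)C)C[C@@](C)(O[Si](CC)(CC)CC)/C=C/CC(=C)[C@@H]2OC(C)=O | intermediate
35 | 5β-acetoxy-8α,10α-dihydroxy-6α,12-olide (8S) | C=C1C(=O)O[C@H]2[C@H]1[C@@H](O)C[C@@](C)(O)/C=C/CC(=C)[C@@H]2OC(C)=O | intermediate
36 | tiglic acid, (E)-2-methylbut-2-enoic acid | C/C=C(\C)C(=O)O | starting material
37 | C8 alkoxyphosphonium tiglate of 35 (not isolated) | C=C1C(=O)O[C@H]2[C@H]1[C@@H](O[P+](c3ccccc3)(c3ccccc3)c3ccccc3)C[C@@](C)(O)/C=C/CC(=C)[C@@H]2OC(C)=O.C/C=C(\C)C(=O)[O-] | intermediate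
38 | CNP0323375.1, 5β-acetoxy-10α-hydroxy-8β-tigloyloxygermacra-1(2)E,4(15),11(13)-trien-12,6α-olide | C=C1C(=O)O[C@H]2[C@H]1[C@H](OC(=O)/C(C)=C/C)C[C@@](C)(O)/C=C/CC(=C)[C@@H]2OC(C)=O | target

Total step count: 21 (steps 1 to 3 prepare the two small reagents 3 and 9).
Longest linear sequence: 18 steps, from (R)-linalool 10 through steps 4 to 21.

Steps most likely to fail

Step 15. The boron enolate may not rearrange before it decomposes, may take the [3,3] or [1,2] path, or C6 may add to the other C7 face if the conformation of the macrocycle overrides the allylic control. Fallback with known chemistry, from 21 back to 28: the sigmatropic shift is done on the open chain and the ten-membered ring is closed afterwards. Amide 21 with LiN(i-Pr)2 in THF at −78 to −20 °C should undergo the amide-enolate [2,3]-Wittig rearrangement to the α-hydroxy amide F1, governed by the same alkene geometry and the same attack anti to the C8–O bond, with C6/C7 isomers separated at this stage. Silylation (TESCl, imidazole) would give the C6 triethylsilyl ether F2 and i-Bu2AlH the aldehyde F3. CrCl2 with catalytic NiCl2 under high dilution would close the ten-membered ring at C4–C5 to the allylic alcohol F4. Dess–Martin oxidation would give the enone F5, and PPTS in MeOH would free the C6 hydroxyl to give 28.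

Step 21. Displacement at C8 has to come from the hindered inner side of the ring, so it may be slow and lose to elimination toward C9 or to acyl transfer with retention; the free 8α-hydroxyl may also relactonise onto C12. Fallback, from 35 to 38: Dess–Martin oxidation, to which the tertiary C10 alcohol is inert, would give the 8-ketone F6. Hydroxyl-directed reduction with Me4NBH(OAc)3 in MeCN/AcOH at −30 °C, with hydride delivered from boron bound to the C10 oxygen, is expected to give the 1,3-anti diol, the 8β,10α-diol F7. Acylation of the secondary hydroxyl with tigloyl chloride, pyridine and catalytic DMAP would then give 38.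

Step 18. Hydride may be delivered to the other face of C5 if the ring conformation overrides Felkin–Anh control, and conjugate reduction of the methylene lactone may compete. Fallback, from 32 to 34: if the 5α-alcohol F8 is the main product of the reduction, it is inverted and acetylated in one operation by a Mitsunobu reaction with acetic acid (PPh3, DIAD), which gives acetate 34.

Further compounds
F1 | step 15 | α-hydroxy Weinreb amide from acyclic [2,3]-Wittig rearrangement of 21 | CON(C)C(=O)[C@@H](O)[C@H](C(=C)COCc1ccc(OC)cc1)[C@@H](O[Si](C)(C)C(C)(C)C)C[C@@](C)(O[Si](CC)(CC)CC)/C=C/CC(Br)=C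
F2 | step 15 | C6 triethylsilyl ether of F1 | CON(C)C(=O)[C@@H](O[Si](CC)(CC)CC)[C@H](C(=C)COCc1ccc(OC)cc1)[C@@H](O[Si](C)(C)C(C)(C)C)C[C@@](C)(O[Si](CC)(CC)CC)/C=C/CC(Br)=C
F3 | step 15 | C5 aldehyde from F2 | O=C[C@@H](O[Si](CC)(CC)CC)[C@H](C(=C)COCc1ccc(OC)cc1)[C@@H](O[Si](C)(C)C(C)(C)C)C[C@@](C)(O[Si](CC)(CC)CC)/C=C/CC(Br)=C
F4 | step 15 | ten-membered allylic alcohol (C5 epimers, C6 OTES) | OC1[C@@H](O[Si](CC)(CC)CC)[C@H](C(=C)COCc2ccc(OC)cc2)[C@@H](O[Si](C)(C)C(C)(C)C)C[C@@](C)(O[Si](CC)(CC)CC)/C=C/CC1=C
F5 | step 15 | ten-membered enone, C6 triethylsilyl ether of 28 | O=C1[C@@H](O[Si](CC)(CC)CC)[C@H](C(=C)COCc2ccc(OC)cc2)[C@@H](O[Si](C)(C)C(C)(C)C)C[C@@](C)(O[Si](CC)(CC)CC)/C=C/CC1=C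
F6 | step 21 | 5β-acetoxy-10α-hydroxy-8-oxo-6α,12-olide | C=C1C(=O)O[C@H]2[C@H]1C(=O)C[C@@](C)(O)/C=C/CC(=C)[C@@H]2OC(C)=O
F7 | step 21 | 5β-acetoxy-8β,10α-dihydroxy-6α,12-olide (8R) | C=C1C(=O)O[C@H]2[C@H]1[C@H](O)C[C@@](C)(O)/C=C/CC(=C)[C@@H]2OC(C)=O
F8 | step 18 | 5α-hydroxy-6α,12-olide (5R epimer of 33) | C=C1C(=O)O[C@H]2[C@H]1[C@@H](O[Si](C)(C)C(C)(C)C)C[C@@](C)(O[Si](CC)(CC)CC)/C=C/CC(=C)[C@H]2O
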